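I froze one number. You wanted a quick figure for beta and delta, and your hunch was that D sets how far L goes, not how fast; I started there.

common to all: L 0.50 M
- summer: D 0.31 M; G 0.025 M; run made earlier
- winter: D 0.99 M; G 0.025 M; run made earlier
- beta: D 1.10 M; G 0.0250 M; time 12 min
- delta: D 0.450 M; G 0.0250 M; time 12 min

- summer (time / min: Z / %, L / %, J / %): 1.00: 6, 90, 4; 3.00: 0, 89, 5; 6.00: 3, 81, 10; 8.00: 0, 80, 14; 12.0: 4, 76, 11
- winter (time / min: Z / %, L / %, J / %): 1.00: 5, 79, 11; 2.00: 7, 56, 33; 3.00: 13, 32, 49; 6.00: 14, 20, 63; 12.0: 14, 10, 67

(each reading ± 2 percentage points)

- which of these there is most of at the end, counted by the L in it, beta (J / L / Z)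
- which of these there is most of at the end, counted by the L in it, delta (J / L / Z)
- how much there is at the end of the one of these that leads, in percent of the L charged: beta
- how much there is at the end of the one of these that leads, in percent of the L charged: delta

In summer, L read 81 % at 6.00 min and 76 % at 12.0 min, so I took the last reading as nearly what its D could do. I defined w, the yield on D, as moles of L used per mole of D charged:

w = L used / D charged = 0.387 (summer)

w = 0.455 (winter)

The two lay close enough to freeze, and I used the one from the run nearer in D.

Delta, L left = 65.2 %

Beta, L used = 100 %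

So I expected L to lead in delta. In beta, by this reckoning, D covered the L charged, and J's winter share of the L used, 74.4 %, put J in the lead at about that figure.

The forecast, made apart from mine, gave J at 73 % for beta and L at 60 % for delta, lower than my delta figure; for delta it took a rate that “decays as D is consumed”.

The flasks gave J at 72.6 % in beta and L at 65.9 % in delta.

    L + D + X → J + 2 X (k = 0.0810 L² mol⁻² s⁻¹)
    L + D → J + X (k = 9.29 × 10⁻⁴ L mol⁻¹ s⁻¹)
    D → E (k = 0.00402 s⁻¹)
    L + G → Q (k = 0.0937 L mol⁻¹ s⁻¹)
    J ⇌ Z (K = 0.220, k = 0.0466 s⁻¹)

In delta, the yield on D came to 0.379, beside the frozen 0.387. D was the limiting reagent there, with 0.525 % of its charge free at the end. Beta and delta differ in their charge of D, and that difference was the main reason for the gap in J between them: J stood at 72.6 % in beta, and at 23.8 % once beta had delta's D. For the flask like beta but with 0.44 M of D, w gave L left at 65.9 %; that flask ended at 66.9 %.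

The numbers in the tables were generated by integration for substances that don't exist.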